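(The numbers of this flask belong to no real substance; the run is a simulation.)

4 questions stand on two flasks, alpha and zeta, which differ in their run time.

    gas phase ⇌ dissolved gas, rate k1*(csat - [dissolved gas]) (k1 = 0.22 /min, csat = 2.9 mM)
    2 dissolved gas → self-condensation product (k2 = 87 /M/min)
    substrate + dissolved gas → target (k3 = 66 /M/min)
    dissolved gas + target → over-reacted product (k4 = 110 /M/min)

| flask | substrate | gas phase | time |
|---|---|---|---|
| alpha | 0.050 M | 2.9 mM (held) | 120 min |
| zeta | 0.050 M | 2.9 mM (held) | 50 min |

- a doubled species enters its step squared and goes two at a time
- at the start none of the gas is dissolved
- run time (alpha): 120 min

* which of the two there is more of at the end, alpha (target / over-reacted product)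
* which of the two there is more of at the end, zeta (target / over-reacted product)
* how much target is there at the end, in percent of the substrate charged: alpha
* how much target is there at the end, in percent of the substrate charged: zeta

How long does a portion of dissolved gas last? Against the substrate at its charge it lasts about 0.303 min, while transfer needs 4.55 min to respond, so a portion is used far sooner than transfer responds, and I take transfer as the rate-limiting step at that charge.

What level does the dissolved gas hold, then? Supply and use balance near 0.193 mM. I replace its whole curve by this flat mean, which gives a steady feed of 0.595 mM/min.

Isn't a flat level the weak spot, since the substrate falls during the run? It is. Each further 0.193 mM of level costs another 6.67% of the full feed, so my feed runs slightly high late in alpha. Self-condensation takes 1.09% of the feed at the flat level, far less than the feed itself, so I drop it.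

What do I carry forward? The gas allowance, the gas fed per substrate charged up to the reading: 1.43 for alpha and 0.595 for zeta.

How does it divide the substrate? Target costs one gas and over-reacted product two. Both steps draw on the same dissolved gas, so the clock cancels and their constants matter as the ratio r, 1.67. With a the fraction of substrate left, target is (a − a^r)/(r − 1). Starting from a as 1 minus half the allowance and correcting once, I get a = 0.164 for alpha and 0.592 for zeta. My alpha target is then 17.2%, with over-reacted product ahead. My zeta target is 26.2%, with target ahead.

The forecast puts over-reacted product ahead in alpha with 19.7% target, and target ahead in zeta with 26.7% target, on the ground that “Gas transfer is the bottleneck”. Its alpha target stands above mine, and so does its zeta target.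

The simulation gives alpha 19.8% target and 60.1% over-reacted product, and zeta 26.7% target and 16.2% over-reacted product. In alpha, the step making target used 1.1 times the gas of the step consuming target at 59.3 min, but 0.61 times at 120 min. Counting one gas in each target and two in each over-reacted product, and leaving aside the gas in dissolved gas and self-condensation product, these two products in alpha hold 1.40 gas per substrate charged at the end, against the allowance of 1.43. Counted the same way, a reading of alpha at 80.0 min holds 0.945, against an allowance of 0.953.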